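**Plan**

1. The last bonds cut are the two aryl O–CH3 bonds; both phenols of the B ring and the benzyl ring travel as methyl ethers.
2. Ring A is cut at C5–C6 and C7–C8. The arc C5(OH)–C6(H)–C7(OH)–C8(CH2Ar) is a 1,3-dioxygenated chain whose ends sit on C4a and C8a, the two carbons of the ring C double bond. It therefore unfolds to an acetyl unit (C6, C7) and a 2-(2-arylethyl)-6-aryl-4-pyrone-3-carboxylate in which the ester carbon is C5 and the lateral CH2 is C8.
3. Ring C is cut at O1–C2 and C4–C4a (arylpropioloyl chloride plus β-keto ester), and the β-keto ester at the C8–CH2Ar bond (acetoacetate dianion plus 4-methoxybenzyl chloride).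
4. Forward: C8–CH2Ar, then C4–C4a by C-acylation, ring C by 6-endo-dig O1–C2 closure, C7–C8 by lateral acetylation, ring A by C5–C6 Claisen closure with aromatization, then O-demethylation.
5. Stereochemistry: the target has no stereocenter and no stereogenic double bond; the single stereocenter on the way (C8 of the acetylated pyrone) is racemic and disappears on aromatization.

Key step: step 6

Remark: methyl acetoacetate, 4-methoxybenzyl chloride, 3-(4-methoxyphenyl)propiolic acid and N-methoxy-N-methylacetamide are taken as purchased. Flavone numbering (O1, C2 … C8a) is used for the atoms of all intermediates.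

**Step 1**
Reactants: 1 methyl acetoacetate; 2 4-methoxybenzyl chloride
Product: 3 methyl 5-(4-methoxyphenyl)-3-oxopentanoate
Conditions: NaH, THF, 0 °C; n-BuLi, 0 °C; then 2, 0 °C to rt; 1 M HCl
Reagents that add atoms: none
Why: Weiler dianion alkylation, in which the terminal carbanion of the acetoacetate dianion is far more nucleophilic than the internal enolate carbon, so the reactive benzylic chloride should be taken up at the γ-carbon only, joining the future C8 to the benzyl CH2.

**Step 2**
Reactants: 4 3-(4-methoxyphenyl)propiolic acid
Product: 5 3-(4-methoxyphenyl)propioloyl chloride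
Conditions: (COCl)2, cat. DMF, CH2Cl2, 0 °C to rt; concentrated and used crude
Reagents that add atoms: oxalyl chloride, ClC(=O)C(=O)Cl
Why: Vilsmeier-type activation by the chloroiminium salt from oxalyl chloride and DMF should convert the acid into its chloride without heating, which spares the conjugated alkyne and the aryl ether.

**Step 3**
Reactants: 3 methyl 5-(4-methoxyphenyl)-3-oxopentanoate; 5 3-(4-methoxyphenyl)propioloyl chloride
Product: 6 methyl 2-[3-(4-methoxyphenyl)prop-2-ynoyl]-5-(4-methoxyphenyl)-3-oxopentanoate (largely enolized tricarbonyl, taken on without purification)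
Conditions: MgCl2, pyridine, CH2Cl2, 0 °C to rt; 1 M HCl
Reagents that add atoms: none
Why: Rathke soft-enolization C-acylation, in which the chelated magnesium enolate of the β-keto ester is acylated on carbon (forming C4–C4a) and the more acidic triacylmethane product stays bound to magnesium, which should prevent a second acylation.

**Step 4**
Reactants: 6 methyl 2-[3-(4-methoxyphenyl)prop-2-ynoyl]-5-(4-methoxyphenyl)-3-oxopentanoate
Product: 7 methyl 6-(4-methoxyphenyl)-2-[2-(4-methoxyphenyl)ethyl]-4-oxo-4H-pyran-3-carboxylate
Conditions: CF3SO3H (10 mol %), CH2Cl2, 0 °C to rt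
Reagents that add atoms: none
Why: Acid-promoted intramolecular oxa-Michael addition (Ruhemann-type γ-pyrone synthesis), in which the enol oxygen of the side-chain ketone attacks the alkyne carbon bearing the 4-methoxyphenyl group, where the protonated ynone carries its positive charge, so a 6-endo-dig closure forming O1–C2 should give the aromatic 4-pyrone.

**Step 5**
Reactants: 7 methyl 6-(4-methoxyphenyl)-2-[2-(4-methoxyphenyl)ethyl]-4-oxo-4H-pyran-3-carboxylate; 8 N-methoxy-N-methylacetamide
Product: 9 methyl 6-(4-methoxyphenyl)-2-[1-(4-methoxyphenyl)-3-oxobutan-2-yl]-4-oxo-4H-pyran-3-carboxylate (racemic)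
Conditions: LiN(SiMe3)2 (2.2 equiv), THF, −78 °C; then 8, −78 to 0 °C; 1 M HCl
Reagents that add atoms: none
Why: Lateral (vinylogous) metalation of a 2-alkyl-4-pyrone followed by Weinreb ketone synthesis, in which the CH2 on C8a is acidified through the C8a=C4a bond by both the C4 carbonyl and the ester and its lithium dienolate should add to the amide on carbon to form C7–C8; the new C8 stereocenter is formed racemic and is removed in step 6.

**Step 6**
Reactants: 9 methyl 6-(4-methoxyphenyl)-2-[1-(4-methoxyphenyl)-3-oxobutan-2-yl]-4-oxo-4H-pyran-3-carboxylate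
Product: 10 5,7-dihydroxy-8-(4-methoxybenzyl)-2-(4-methoxyphenyl)-4H-chromen-4-one
Conditions: LiN(i-Pr)2 (3 equiv), THF, −78 to 0 °C; 1 M HCl
Reagents that add atoms: none
Why: Proposed new method: the first equivalent of base should remove the acidic C8–H and a second the terminal methyl proton, giving a dianion of the acetoacetate-dianion type whose terminal carbon (C6) adds to the ester carbonyl on C4a (C5); loss of methoxide then gives a cyclic 1,3-dione that is deprotonated at once to the aromatic 5,7-bis(phenoxide), which makes the closure irreversible. The closest known reactions are the base-mediated intramolecular Claisen cyclization of 2-(2-oxopropyl)benzoates to naphthalene-1,3-diols and the Staunton–Weinreb toluate-anion annulation, whereas a 4-pyrone-3-carboxylate has not served as the ester partner. Ring A (C4a–C5–C6–C7–C8–C8a) closes in a 6-(enolendo)-exo-trig mode, which is allowed for enolates. No stereocenter is formed, and the racemic C8 center becomes an sp2 carbon. The step needs C-acylation by C6 in place of O-acylation by the enolate oxygen (a fused enol lactone) or aldol addition to the equidistant C4 carbonyl (reversible and unproductive), and it needs ring C to stay closed: the dianion puts the most reactive nucleophile on C6, the C8 carbanion could only close a four-membered ring, the ester and the oxopropyl arm are held cis on the C4a=C8a bond, and a hindered amide base facing a pyrone substituted at C2 and C8a should not open it. The benzyl group cannot end up at C6, because its carbon was already tied to C8a while ring A was still open.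

**Step 7**
Reactants: 10 5,7-dihydroxy-8-(4-methoxybenzyl)-2-(4-methoxyphenyl)-4H-chromen-4-one
Product: 11 5,7-dihydroxy-8-(4-hydroxybenzyl)-2-(4-hydroxyphenyl)-4H-chromen-4-one (8-(4-hydroxybenzyl)apigenin)
Conditions: BBr3 (6 equiv), CH2Cl2, −78 °C to rt; then H2O
Reagents that add atoms: none
Why: Lewis-acid ether cleavage, in which BBr3 binds each aryl methyl ether oxygen and bromide removes the methyl group by SN2 attack; the cold anhydrous medium should leave the pyrone closed, so the acid-induced ring opening behind a Wessely–Moser shift of the benzyl group to C6 is avoided.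

**Compound list**

1 | methyl acetoacetate | COC(=O)CC(C)=O | starting material
2 | 4-methoxybenzyl chloride | COc1ccc(CCl)cc1 | starting material
3 | methyl 5-(4-methoxyphenyl)-3-oxopentanoate | COC(=O)CC(=O)CCc1ccc(OC)cc1 | intermediate
4 | 3-(4-methoxyphenyl)propiolic acid | COc1ccc(C#CC(=O)O)cc1 | starting material
5 | 3-(4-methoxyphenyl)propioloyl chloride | COc1ccc(C#CC(=O)Cl)cc1 | intermediate
6 | methyl 2-[3-(4-methoxyphenyl)prop-2-ynoyl]-5-(4-methoxyphenyl)-3-oxopentanoate | COC(=O)C(C(=O)C#Cc1ccc(OC)cc1)C(=O)CCc1ccc(OC)cc1 | intermediate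
7 | methyl 6-(4-methoxyphenyl)-2-[2-(4-methoxyphenyl)ethyl]-4-oxo-4H-pyran-3-carboxylate | COC(=O)c1c(CCc2ccc(OC)cc2)oc(-c2ccc(OC)cc2)cc1=O | intermediate
8 | N-methoxy-N-methylacetamide | CON(C)C(C)=O | starting material
9 | methyl 6-(4-methoxyphenyl)-2-[1-(4-methoxyphenyl)-3-oxobutan-2-yl]-4-oxo-4H-pyran-3-carboxylate (racemic) | COC(=O)c1c(C(Cc2ccc(OC)cc2)C(C)=O)oc(-c2ccc(OC)cc2)cc1=O | intermediate
10 | 5,7-dihydroxy-8-(4-methoxybenzyl)-2-(4-methoxyphenyl)-4H-chromen-4-one | O=c1cc(-c2ccc(OC)cc2)oc2c(Cc3ccc(OC)cc3)c(O)cc(O)c12 | intermediate
11 | 5,7-dihydroxy-8-(4-hydroxybenzyl)-2-(4-hydroxyphenyl)-4H-chromen-4-one | O=c1cc(-c2ccc(O)cc2)oc2c(Cc3ccc(O)cc3)c(O)cc(O)c12 | target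

**Count**

Total steps: 7. Longest linear sequence: 6 steps (steps 1, 3, 4, 5, 6, 7; the branch through step 2 is equally long).

**Steps most likely to fail**

Step 6 (key step). The dianion may not form cleanly, so that the monoanion closes through oxygen to an enol lactone, or the base may open ring C, after which recyclization could scramble the position of the benzyl group. The fallback uses known chemistry throughout and brings the benzyl group to C8 of a finished flavone by cross-coupling. It sets out from compound 2, which is converted with Zn dust and LiCl in THF into (4-methoxybenzyl)zinc chloride F1. Purchased 4′,5,7-trimethoxyflavone F2 is iodinated with I2 and CF3CO2Ag in CH2Cl2, which should go to C8, the usual site of halogenation in 5,7-dialkoxyflavones, to give 8-iodo-5,7-dimethoxy-2-(4-methoxyphenyl)-4H-chromen-4-one F3. Negishi coupling of F3 with F1 (Pd(OAc)2, SPhos, THF, rt to 50 °C) should give 5,7-dimethoxy-8-(4-methoxybenzyl)-2-(4-methoxyphenyl)-4H-chromen-4-one F4. Cleavage of all four methyl ethers with excess BBr3 in CH2Cl2 (0 °C to rt, prolonged) brings the sequence back to the route at the target 11.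

Step 5. The hindered, doubly stabilized secondary carbanion may add too slowly to the Weinreb amide and be returned as starting pyrone on quench, or it may be acylated on the C4 oxygen. The fallback reverses the order of the two bond formations at C8, so that acetylation meets an unhindered primary lateral carbanion and the benzyl group enters by alkylation of a soft, doubly activated carbanion. It sets out from compound 1, which is C-acylated with 5 (MgCl2, pyridine, CH2Cl2, as in step 3) to methyl 2-acetyl-5-(4-methoxyphenyl)-3-oxopent-4-ynoate F5. Cyclization (CF3SO3H cat., CH2Cl2, as in step 4) should give methyl 6-(4-methoxyphenyl)-2-methyl-4-oxo-4H-pyran-3-carboxylate F6. Lateral lithiation (LiN(SiMe3)2, THF, −78 °C) and acetylation with 8 should give methyl 6-(4-methoxyphenyl)-4-oxo-2-(2-oxopropyl)-4H-pyran-3-carboxylate F7. C-benzylation of its acidic CH2 with 2 (K2CO3, acetone, reflux) returns to the route at compound 9.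

Step 4. Ring closure may take the wrong course, by 5-exo-dig attack or by attack of the ester carbonyl oxygen, or the ynone may be hydrated under acid. The fallback builds ring C at the dihydro level, where only 6-endo attack on the β-carbon of an enone is open, and then dehydrogenates it. It sets out from compound 3, which is C-acylated (MgCl2, pyridine, CH2Cl2) with purchased (E)-4-methoxycinnamoyl chloride F8 to give methyl 2-[(E)-3-(4-methoxyphenyl)prop-2-enoyl]-5-(4-methoxyphenyl)-3-oxopentanoate F9. Heating F9 with catalytic I2 in DMSO, the conditions that turn 2′-hydroxychalcones into flavones, should close it by oxa-Michael addition to methyl 6-(4-methoxyphenyl)-2-[2-(4-methoxyphenyl)ethyl]-4-oxo-5,6-dihydro-4H-pyran-3-carboxylate F10 and dehydrogenate this in the same pot, returning to the route at compound 7.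

**Further compounds**

F1 | step 6 | (4-methoxybenzyl)zinc chloride | COc1ccc(C[Zn]Cl)cc1
F2 | step 6 | 4′,5,7-trimethoxyflavone (purchased) | COc1ccc(-c2cc(=O)c3c(OC)cc(OC)cc3o2)cc1
F3 | step 6 | 8-iodo-5,7-dimethoxy-2-(4-methoxyphenyl)-4H-chromen-4-one | COc1ccc(-c2cc(=O)c3c(OC)cc(OC)c(I)c3o2)cc1
F4 | step 6 | 5,7-dimethoxy-8-(4-methoxybenzyl)-2-(4-methoxyphenyl)-4H-chromen-4-one | COc1ccc(Cc2c(OC)cc(OC)c3c(=O)cc(-c4ccc(OC)cc4)oc23)cc1
F5 | step 5 | methyl 2-acetyl-5-(4-methoxyphenyl)-3-oxopent-4-ynoate | COC(=O)C(C(C)=O)C(=O)C#Cc1ccc(OC)cc1
F6 | step 5 | methyl 6-(4-methoxyphenyl)-2-methyl-4-oxo-4H-pyran-3-carboxylate | COC(=O)c1c(C)oc(-c2ccc(OC)cc2)cc1=O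
F7 | step 5 | methyl 6-(4-methoxyphenyl)-4-oxo-2-(2-oxopropyl)-4H-pyran-3-carboxylate | COC(=O)c1c(CC(C)=O)oc(-c2ccc(OC)cc2)cc1=O
F8 | step 4 | (E)-4-methoxycinnamoyl chloride (purchased) | COc1ccc(/C=C/C(Cl)=O)cc1
F9 | step 4 | methyl 2-[(E)-3-(4-methoxyphenyl)prop-2-enoyl]-5-(4-methoxyphenyl)-3-oxopentanoate | COC(=O)C(C(=O)/C=C/c1ccc(OC)cc1)C(=O)CCc1ccc(OC)cc1
F10 | step 4 | methyl 6-(4-methoxyphenyl)-2-[2-(4-methoxyphenyl)ethyl]-4-oxo-5,6-dihydro-4H-pyran-3-carboxylate (racemic) | COC(=O)C1=C(CCc2ccc(OC)cc2)OC(c2ccc(OC)cc2)CC1=O
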